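## Retrosynthetic overview

- **Feature:** in the 4-pyranone (ring C), C4(=O), C3 and C2 are the ester carbon, alpha carbon and aryl ketone carbon of a beta-keto ester. That keto ester lies inside the seven-membered oxepine (ring D: C2, C3, CH2, (R)-CH, O, C2', C1') fused to ring B. Ring A, without its 7-O-methyl and C6 alkenyl groups, is threefold-symmetric phloroglucinol.
- **Late disconnections:** C6–C1'' (Suzuki coupling on a 6-iodide placed ortho to the chelated 5-OH), 7-O–CH3, and the two Si–O bonds.
- **Key disconnection:** C4–C4a and O1–C2 are cut together, back to phloroglucinol and a tert-butyl 5-oxobenzoxepine-4-carboxylate that serves as an acylketene source.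
- **Keto ester:** C4–C5 (Dieckmann closure of ring D onto a salicylate), the two carbinol methyls (Grignard addition to an alpha-aryloxy ester), and O–C2 (Mitsunobu inversion of an (S)-2-hydroxyglutarate from L-glutamic acid, the source of the single (R) centre).
- **Ring order:** B (bought) → D (step 7) → C, which brings ring A with it (step 8).

Key step: step 8

Remark on names: the tetracycles are named as 6,7-dihydrochromeno[3,2-d][1]benzoxepin-8-ones. In that numbering C3 = C4' of ring B, O5 = oxepine oxygen, C6 = stereocentre, C7 = methylene, C8 = chromone C4, and C9–C12 = chromone C5–C8. The discussion uses chromone numbering.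

Assumption: the alpha carbon of the beta-keto ester, and of the diketone derived from it, is enolisable and is left unspecified. Phloroglucinol is used in its dried, anhydrous form.

## Route

Step 1
Reactants: 1 methyl 2,4-dihydroxybenzoate
Product: 2 methyl 2-hydroxy-4-(triisopropylsilyloxy)benzoate
Conditions: TIPSCl (1.05 equiv), imidazole, DMF, 0 °C → rt
Reagents that add atoms: triisopropylsilyl chloride, CC(C)[Si](Cl)(C(C)C)C(C)C
Why: Imidazole-promoted silyl ether formation is site-selective because the 2-OH is held in a hydrogen bond to the ester carbonyl and is crowded by it, so the bulky chlorosilane should react only at the free 4-OH.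

Step 2
Reactants: 3 L-glutamic acid 5-tert-butyl ester, (2S)-2-amino-5-tert-butoxy-5-oxopentanoic acid
Product: 4 (2S)-5-tert-butoxy-2-hydroxy-5-oxopentanoic acid
Conditions: NaNO2 (2 equiv), AcOH–H2O (1:4), 0 °C → rt
Reagents that add atoms: water, O
Why: Diazotisation–hydrolysis of an alpha-amino acid runs with participation of the neighbouring carboxylate and hence with double inversion, so the (S) configuration of L-glutamate should be retained in the hydroxy acid, and cold dilute acetic acid leaves the tert-butyl ester intact.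

Step 3
Reactants: 4 (2S)-5-tert-butoxy-2-hydroxy-5-oxopentanoic acid
Product: 5 5-tert-butyl 1-methyl (2S)-2-hydroxypentanedioate
Conditions: MeI (1.2 equiv), KHCO3 (1.5 equiv), DMF, rt
Reagents that add atoms: iodomethane, CI
Why: Carboxylate alkylation (SN2 on iodomethane) under bicarbonate, a base too weak to deprotonate the alcohol, to enolise the stereocentre or to start lactonisation onto the tert-butyl ester.

Step 4
Reactants: 2 methyl 2-hydroxy-4-(triisopropylsilyloxy)benzoate, 5 5-tert-butyl 1-methyl (2S)-2-hydroxypentanedioate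
Product: 6 methyl 2-{[(2R)-5-tert-butoxy-1-methoxy-1,5-dioxopentan-2-yl]oxy}-4-(triisopropylsilyloxy)benzoate
Conditions: PPh3, DIAD (1.3 equiv each), THF, 0 °C → rt
Reagents that add atoms: none
Why: Mitsunobu etherification of an alpha-hydroxy ester by a phenol is a clean SN2 process at the activated carbinol carbon, so (S)-5 should give the (R)-aryl ether by inversion, which sets the only stereocentre of the target under neutral conditions that the silyl ether and the tert-butyl ester tolerate.

Step 5
Reactants: 6 methyl 2-{[(2R)-5-tert-butoxy-1-methoxy-1,5-dioxopentan-2-yl]oxy}-4-(triisopropylsilyloxy)benzoate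
Product: 7 methyl 2-{[(3R)-6-tert-butoxy-2-hydroxy-2-methyl-6-oxohexan-3-yl]oxy}-4-(triisopropylsilyloxy)benzoate
Conditions: MeMgBr (2.3 equiv), THF, −78 → −30 °C; AcOH in THF at −78 °C
Reagents that add atoms: methylmagnesium bromide, C[Mg]Br
Why: Double Grignard addition to an ester, chemoselective because the alpha-aryloxy methyl ester is inductively activated and can chelate magnesium, whereas the 2,4-dioxygenated benzoate is a crowded vinylogous carbonate and the tert-butyl ester is shielded; addition at low temperature outruns enolisation, so the (R) centre is kept, and the cold acid quench prevents lactonisation of the alkoxide.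

Step 6
Reactants: 7 methyl 2-{[(3R)-6-tert-butoxy-2-hydroxy-2-methyl-6-oxohexan-3-yl]oxy}-4-(triisopropylsilyloxy)benzoate
Product: 8 methyl 2-{[(3R)-6-tert-butoxy-2-methyl-6-oxo-2-(triethylsilyloxy)hexan-3-yl]oxy}-4-(triisopropylsilyloxy)benzoate
Conditions: TESOTf (1.2 equiv), 2,6-lutidine, CH2Cl2, −78 → −20 °C
Reagents that add atoms: triethylsilyl trifluoromethanesulfonate, CC[Si](CC)(CC)OS(=O)(=O)C(F)(F)F
Why: Silyl triflate/lutidine silylation is the standard way to cap a hindered tertiary alcohol, and the cap is needed so that no oxygen nucleophile of the substrate can attack an ester in step 7 or the ketene in step 8.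

Step 7
Reactants: 8 methyl 2-{[(3R)-6-tert-butoxy-2-methyl-6-oxo-2-(triethylsilyloxy)hexan-3-yl]oxy}-4-(triisopropylsilyloxy)benzoate
Product: 9 tert-butyl (2R)-5-oxo-2-[2-(triethylsilyloxy)propan-2-yl]-8-(triisopropylsilyloxy)-2,3,4,5-tetrahydro-1-benzoxepine-4-carboxylate
Conditions: LiN(SiMe3)2 (2.2 equiv), THF, −78 → 0 °C; AcOH
Reagents that add atoms: none
Why: Dieckmann condensation (7-exo-trig), the classical entry to 5-oxo-tetrahydro-1-benzoxepine-4-carboxylates: only the tert-butyl ester has alpha hydrogens, only the methyl benzoate can lose alkoxide readily, and deprotonation of the beta-keto ester by the second equivalent of base makes the closure irreversible, the new C4 centre being enolisable and of no consequence.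

Step 8
Reactants: 9 tert-butyl (2R)-5-oxo-2-[2-(triethylsilyloxy)propan-2-yl]-8-(triisopropylsilyloxy)-2,3,4,5-tetrahydro-1-benzoxepine-4-carboxylate, 10 phloroglucinol
Product: 13 (6R)-9,11-dihydroxy-6-[2-(triethylsilyloxy)propan-2-yl]-3-(triisopropylsilyloxy)-6,7-dihydrochromeno[3,2-d][1]benzoxepin-8-one, via acylketene 11 (not isolated), via trihydroxyaryl diketone 12 (not isolated)
Conditions: 10 (anhydrous, 3 equiv), Ph2O, 140 °C then 200 °C, slow Ar stream to carry off t-BuOH and H2O
Reagents that add atoms: none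
Why: The enol form of 9 loses tert-butanol through a six-centre transition state from about 130 °C and gives alpha-oxoketene 11; O-acylation of 10 is reversible at this temperature, whereas attack by a ring carbon of the strongly enolic phloroglucinol followed by rearomatisation is not, and it forms C4–C4a in 12. One of the two ortho hydroxyls of 12 then adds to the benzoxepinone carbonyl (6-exo-trig) and loss of water creates O1–C2 and the C2=C3 double bond, so ring C is closed and the product leaves all equilibria as an aromatic 4-pyranone. The closest known reactions are the Mentzer thermal chromone synthesis from phenols and beta-keto esters (cyclic and alpha-substituted ones, and aroylacetates with phloroglucinol) and the thermal acylketene transfer from tert-butyl beta-keto esters. No stereocentre is made: the labile C4 centre of 9 becomes sp2, and the (R) centre is an ether carbon whose hydrogen is not acidic, so it is carried through unchanged. The step needs chromone over coumarin selectivity, which is secured by the absence of acid and by the ketone of 9 being a doubly oxygen-donated aryl ketone that no ring carbon attacks, and it needs no regiocontrol in ring A because all three CH and all three OH of 10 are equivalent. Excess 10 suppresses a second annulation of 13, and the gas stream removes the water that would otherwise hydrate 11 and decarboxylate it.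

Step 9
Reactants: 13 (6R)-9,11-dihydroxy-6-[2-(triethylsilyloxy)propan-2-yl]-3-(triisopropylsilyloxy)-6,7-dihydrochromeno[3,2-d][1]benzoxepin-8-one
Product: 14 (6R)-9-hydroxy-11-methoxy-6-[2-(triethylsilyloxy)propan-2-yl]-3-(triisopropylsilyloxy)-6,7-dihydrochromeno[3,2-d][1]benzoxepin-8-one
Conditions: MeOH (1.1 equiv), PPh3, DIAD, THF, 0 °C → rt
Reagents that add atoms: methanol, CO
Why: Mitsunobu O-methylation picks the acidic, non-chelated 7-OH because the 5-OH is locked in a hydrogen bond to C4=O, and the neutral medium spares the 4'-silyl ether, which is conjugated to the carbonyl and therefore sensitive to base.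

Step 10
Reactants: 14 (6R)-9-hydroxy-11-methoxy-6-[2-(triethylsilyloxy)propan-2-yl]-3-(triisopropylsilyloxy)-6,7-dihydrochromeno[3,2-d][1]benzoxepin-8-one
Product: 15 (6R)-9-hydroxy-10-iodo-11-methoxy-6-[2-(triethylsilyloxy)propan-2-yl]-3-(triisopropylsilyloxy)-6,7-dihydrochromeno[3,2-d][1]benzoxepin-8-one
Conditions: BnMe3N·ICl2 (1.05 equiv), CaCO3, CH2Cl2–MeOH (5:2), rt
Reagents that add atoms: benzyltrimethylammonium dichloroiodate, C[N+](C)(C)Cc1ccccc1.Cl[I-]Cl
Why: Electrophilic aromatic iodination with buffered dichloroiodate, a system that iodinates free phenols but not aryl ethers and that places iodine ortho to the free 5-OH (C6) of 5-hydroxy-7-alkoxyflavones, so ring B, which carries only ether oxygens, should stay untouched.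

Step 11
Reactants: 16 3-methylbut-1-yne
Product: 17 (E)-4,4,5,5-tetramethyl-2-(3-methylbut-1-enyl)-1,3,2-dioxaborolane
Conditions: pinacolborane, Cp2ZrHCl (5 mol %), Et3N (10 mol %), neat, sealed tube, 60 °C
Reagents that add atoms: pinacolborane, [H]B1OC(C)(C)C(C)(C)O1
Why: Zirconium-catalysed alkyne hydroboration is a syn, anti-Markovnikov addition of H–B, which should give the (E)-1-alkenylboronate only.

Step 12
Reactants: 15 (6R)-9-hydroxy-10-iodo-11-methoxy-6-[2-(triethylsilyloxy)propan-2-yl]-3-(triisopropylsilyloxy)-6,7-dihydrochromeno[3,2-d][1]benzoxepin-8-one, 17 (E)-4,4,5,5-tetramethyl-2-(3-methylbut-1-enyl)-1,3,2-dioxaborolane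
Product: 18 (6R)-9-hydroxy-11-methoxy-10-[(E)-3-methylbut-1-enyl]-6-[2-(triethylsilyloxy)propan-2-yl]-3-(triisopropylsilyloxy)-6,7-dihydrochromeno[3,2-d][1]benzoxepin-8-one
Conditions: 17 (1.5 equiv), Pd(OAc)2 (5 mol %), SPhos (10 mol %), K3PO4 (3 equiv), THF–H2O (10:1), 60 °C
Reagents that add atoms: none
Why: Suzuki–Miyaura coupling transfers the alkenyl group with retention of the E geometry, and the bulky electron-rich biarylphosphine lets zerovalent palladium insert into the iodide flanked by OH and OMe.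

Step 13
Reactants: 18 (6R)-9-hydroxy-11-methoxy-10-[(E)-3-methylbut-1-enyl]-6-[2-(triethylsilyloxy)propan-2-yl]-3-(triisopropylsilyloxy)-6,7-dihydrochromeno[3,2-d][1]benzoxepin-8-one
Product: 19 (6R)-3,9-dihydroxy-6-(2-hydroxypropan-2-yl)-11-methoxy-10-[(E)-3-methylbut-1-enyl]-6,7-dihydrochromeno[3,2-d][1]benzoxepin-8-one (CNP0216454.1)
Conditions: Bu4NF (3 equiv), AcOH (3 equiv), THF, 0 °C → rt
Reagents that add atoms: none
Why: Fluoride-induced cleavage of both Si–O bonds, buffered with acetic acid so that neither strong base nor strong acid meets the electron-rich styrene, the tertiary alcohol or the (R) ether centre.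

## Compound list

1 | methyl 2,4-dihydroxybenzoate | COC(=O)c1ccc(O)cc1O | starting material
2 | methyl 2-hydroxy-4-(triisopropylsilyloxy)benzoate | COC(=O)c1ccc(O[Si](C(C)C)(C(C)C)C(C)C)cc1O | intermediate
3 | L-glutamic acid 5-tert-butyl ester, (2S)-2-amino-5-tert-butoxy-5-oxopentanoic acid | N[C@@H](CCC(=O)OC(C)(C)C)C(=O)O | starting material
4 | (2S)-5-tert-butoxy-2-hydroxy-5-oxopentanoic acid | O[C@@H](CCC(=O)OC(C)(C)C)C(=O)O | intermediate
5 | 5-tert-butyl 1-methyl (2S)-2-hydroxypentanedioate | O[C@@H](CCC(=O)OC(C)(C)C)C(=O)OC | intermediate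
6 | methyl 2-{[(2R)-5-tert-butoxy-1-methoxy-1,5-dioxopentan-2-yl]oxy}-4-(triisopropylsilyloxy)benzoate | COC(=O)c1ccc(O[Si](C(C)C)(C(C)C)C(C)C)cc1O[C@H](CCC(=O)OC(C)(C)C)C(=O)OC | intermediate
7 | methyl 2-{[(3R)-6-tert-butoxy-2-hydroxy-2-methyl-6-oxohexan-3-yl]oxy}-4-(triisopropylsilyloxy)benzoate | COC(=O)c1ccc(O[Si](C(C)C)(C(C)C)C(C)C)cc1O[C@H](CCC(=O)OC(C)(C)C)C(C)(C)O | intermediate
8 | methyl 2-{[(3R)-6-tert-butoxy-2-methyl-6-oxo-2-(triethylsilyloxy)hexan-3-yl]oxy}-4-(triisopropylsilyloxy)benzoate | COC(=O)c1ccc(O[Si](C(C)C)(C(C)C)C(C)C)cc1O[C@H](CCC(=O)OC(C)(C)C)C(C)(C)O[Si](CC)(CC)CC | intermediate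
9 | tert-butyl (2R)-5-oxo-2-[2-(triethylsilyloxy)propan-2-yl]-8-(triisopropylsilyloxy)-2,3,4,5-tetrahydro-1-benzoxepine-4-carboxylate (C4 unspecified) | CC(C)(C)OC(=O)C1C[C@H](C(C)(C)O[Si](CC)(CC)CC)Oc2cc(O[Si](C(C)C)(C(C)C)C(C)C)ccc2C1=O | intermediate
10 | phloroglucinol (benzene-1,3,5-triol) | Oc1cc(O)cc(O)c1 | starting material
11 | acylketene, (2R)-4-(oxomethylidene)-2-[2-(triethylsilyloxy)propan-2-yl]-8-(triisopropylsilyloxy)-3,4-dihydro-1-benzoxepin-5(2H)-one | O=C=C1C[C@H](C(C)(C)O[Si](CC)(CC)CC)Oc2cc(O[Si](C(C)C)(C(C)C)C(C)C)ccc2C1=O | intermediate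
12 | (2R)-4-(2,4,6-trihydroxybenzoyl)-2-[2-(triethylsilyloxy)propan-2-yl]-8-(triisopropylsilyloxy)-3,4-dihydro-1-benzoxepin-5(2H)-one (C4 unspecified) | O=C(c1c(O)cc(O)cc1O)C1C[C@H](C(C)(C)O[Si](CC)(CC)CC)Oc2cc(O[Si](C(C)C)(C(C)C)C(C)C)ccc2C1=O | intermediate
13 | (6R)-9,11-dihydroxy-6-[2-(triethylsilyloxy)propan-2-yl]-3-(triisopropylsilyloxy)-6,7-dihydrochromeno[3,2-d][1]benzoxepin-8-one | Oc1cc2oc3c(c(=O)c2c(O)c1)C[C@H](C(C)(C)O[Si](CC)(CC)CC)Oc1cc(O[Si](C(C)C)(C(C)C)C(C)C)ccc1-3 | intermediate
14 | (6R)-9-hydroxy-11-methoxy-6-[2-(triethylsilyloxy)propan-2-yl]-3-(triisopropylsilyloxy)-6,7-dihydrochromeno[3,2-d][1]benzoxepin-8-one | COc1cc2oc3c(c(=O)c2c(O)c1)C[C@H](C(C)(C)O[Si](CC)(CC)CC)Oc1cc(O[Si](C(C)C)(C(C)C)C(C)C)ccc1-3 | intermediate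
15 | (6R)-9-hydroxy-10-iodo-11-methoxy-6-[2-(triethylsilyloxy)propan-2-yl]-3-(triisopropylsilyloxy)-6,7-dihydrochromeno[3,2-d][1]benzoxepin-8-one | COc1cc2oc3c(c(=O)c2c(O)c1I)C[C@H](C(C)(C)O[Si](CC)(CC)CC)Oc1cc(O[Si](C(C)C)(C(C)C)C(C)C)ccc1-3 | intermediate
16 | 3-methylbut-1-yne | CC(C)C#C | starting material
17 | (E)-4,4,5,5-tetramethyl-2-(3-methylbut-1-enyl)-1,3,2-dioxaborolane | CC(C)/C=C/B1OC(C)(C)C(C)(C)O1 | intermediate
18 | (6R)-9-hydroxy-11-methoxy-10-[(E)-3-methylbut-1-enyl]-6-[2-(triethylsilyloxy)propan-2-yl]-3-(triisopropylsilyloxy)-6,7-dihydrochromeno[3,2-d][1]benzoxepin-8-one | COc1cc2oc3c(c(=O)c2c(O)c1/C=C/C(C)C)C[C@H](C(C)(C)O[Si](CC)(CC)CC)Oc1cc(O[Si](C(C)C)(C(C)C)C(C)C)ccc1-3 | intermediate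
19 | (6R)-3,9-dihydroxy-6-(2-hydroxypropan-2-yl)-11-methoxy-10-[(E)-3-methylbut-1-enyl]-6,7-dihydrochromeno[3,2-d][1]benzoxepin-8-one | COc1cc2oc3c(c(=O)c2c(O)c1/C=C/C(C)C)C[C@H](C(C)(C)O)Oc1cc(O)ccc1-3 | target

## Step count and risks

Total step count: 13.
Longest linear sequence: 11 (steps 2–10, 12 and 13).

**Risk 1, step 8.**
- What may go wrong: acyl transfer may stop at oxygen. The water of condensation may hydrate the ketene, which then decarboxylates. Silyl groups may migrate to the excess phenol at 200 °C.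
- Fallback (sets out from 9, comes back at 12 and so at 13): the C3–C4 bond is made by enolate acylation instead of C4–C4a. Heating 9 in wet toluene at 110 °C should hydrate the ketene and decarboxylate it to (2R)-2-[2-(triethylsilyloxy)propan-2-yl]-8-(triisopropylsilyloxy)-3,4-dihydro-1-benzoxepin-5(2H)-one F1. Its lithium enolate (LiN(SiMe3)2, THF, −78 °C) is acylated with 2,4,6-tris(benzyloxy)benzoyl chloride to (2R)-4-[2,4,6-tris(benzyloxy)benzoyl]-2-[2-(triethylsilyloxy)propan-2-yl]-8-(triisopropylsilyloxy)-3,4-dihydro-1-benzoxepin-5(2H)-one F2. Hydrogenolysis (H2, Pd on carbon, EtOAc), harmless at this alkene-free stage, uncovers 12. Brief heating in toluene with catalytic pyridinium p-toluenesulfonate closes 12 to 13.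

**Risk 2, step 5.**
- What may go wrong: discrimination between the three esters may be lost (attack on the benzoate). The magnesium alkoxide may lactonise. Enolisation of the alpha-aryloxy ester may erode the configuration.
- Fallback (sets out from 5, comes back at 8): the benzoate is introduced only after the Grignard step. 4-Bromoresorcinol is silylated at the less hindered hydroxyl (TIPSCl, imidazole) to 2-bromo-5-(triisopropylsilyloxy)phenol F3. Mitsunobu coupling with 5 gives 5-tert-butyl 1-methyl (2R)-2-[2-bromo-5-(triisopropylsilyloxy)phenoxy]pentanedioate F4. MeMgBr now meets a single methyl ester and gives tert-butyl (4R)-4-[2-bromo-5-(triisopropylsilyloxy)phenoxy]-5-hydroxy-5-methylhexanoate F5. TESOTf and 2,6-lutidine give tert-butyl (4R)-4-[2-bromo-5-(triisopropylsilyloxy)phenoxy]-5-methyl-5-(triethylsilyloxy)hexanoate F6. Bromine–lithium exchange (n-BuLi, THF, −78 °C) followed by ClCO2Me gives 8.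

**Risk 3, step 10.**
- What may go wrong: iodination may occur para to the 5-OH (C8), or twofold iodination of ring A may take place.
- Fallback (sets out from 14, comes back at 18, bypassing steps 10–12): magnesium phenoxide-directed ortho-formylation (MgCl2, Et3N, paraformaldehyde, MeCN, reflux) delivers formaldehyde within the phenoxide complex, so it can reach only the carbon next to the 5-OH. It gives (6R)-9-hydroxy-11-methoxy-8-oxo-6-[2-(triethylsilyloxy)propan-2-yl]-3-(triisopropylsilyloxy)-6,7-dihydrochromeno[3,2-d][1]benzoxepine-10-carbaldehyde F7. Julia–Kocienski olefination with 5-(2-methylpropylsulfonyl)-1-phenyl-1H-tetrazole (KN(SiMe3)2, 2.2 equiv, THF, −78 °C → rt) should give the E-alkene 18.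

## Further compounds

F1 | step 8 | (2R)-2-[2-(triethylsilyloxy)propan-2-yl]-8-(triisopropylsilyloxy)-3,4-dihydro-1-benzoxepin-5(2H)-one | O=C1CC[C@H](C(C)(C)O[Si](CC)(CC)CC)Oc2cc(O[Si](C(C)C)(C(C)C)C(C)C)ccc12
F2 | step 8 | (2R)-4-[2,4,6-tris(benzyloxy)benzoyl]-2-[2-(triethylsilyloxy)propan-2-yl]-8-(triisopropylsilyloxy)-3,4-dihydro-1-benzoxepin-5(2H)-one | O=C(c1c(OCc2ccccc2)cc(OCc2ccccc2)cc1OCc1ccccc1)C1C[C@H](C(C)(C)O[Si](CC)(CC)CC)Oc2cc(O[Si](C(C)C)(C(C)C)C(C)C)ccc2C1=O
F3 | step 5 | 2-bromo-5-(triisopropylsilyloxy)phenol | Oc1cc(O[Si](C(C)C)(C(C)C)C(C)C)ccc1Br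
F4 | step 5 | 5-tert-butyl 1-methyl (2R)-2-[2-bromo-5-(triisopropylsilyloxy)phenoxy]pentanedioate | Brc1ccc(O[Si](C(C)C)(C(C)C)C(C)C)cc1O[C@H](CCC(=O)OC(C)(C)C)C(=O)OC
F5 | step 5 | tert-butyl (4R)-4-[2-bromo-5-(triisopropylsilyloxy)phenoxy]-5-hydroxy-5-methylhexanoate | Brc1ccc(O[Si](C(C)C)(C(C)C)C(C)C)cc1O[C@H](CCC(=O)OC(C)(C)C)C(C)(C)O
F6 | step 5 | tert-butyl (4R)-4-[2-bromo-5-(triisopropylsilyloxy)phenoxy]-5-methyl-5-(triethylsilyloxy)hexanoate | Brc1ccc(O[Si](C(C)C)(C(C)C)C(C)C)cc1O[C@H](CCC(=O)OC(C)(C)C)C(C)(C)O[Si](CC)(CC)CC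
F7 | step 10 | (6R)-9-hydroxy-11-methoxy-8-oxo-6-[2-(triethylsilyloxy)propan-2-yl]-3-(triisopropylsilyloxy)-6,7-dihydrochromeno[3,2-d][1]benzoxepine-10-carbaldehyde | COc1cc2oc3c(c(=O)c2c(O)c1C=O)C[C@H](C(C)(C)O[Si](CC)(CC)CC)Oc1cc(O[Si](C(C)C)(C(C)C)C(C)C)ccc1-3
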